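**Strategy.** The plan reads the lactone carbonyl C12 and the ring oxygen as one molecule of CO2 inserted between C11 and C6 of the α-methylene-γ-butyrolactone. In one pot, CO2 is first joined to the vinylic carbon C11 of an alkenylboronate (Cu-catalysed carboxylation, C11–C12), and the carboxylate then adds to the inner terminus C6 of a terminal allene (Au-catalysed 5-exo lactonisation, O–C6). The step exploits that C11 is vinylic and C6 allylic to the C4=C5 alkene. It closes the ring O–C6–C7–C11–C12, sets C6 trans to the C7 side chain and leaves C5 as a vinyl group for the later ring-closing metathesis. The precursor is an acyclic 3-(1-borylvinyl)-1,2-diene made from a cis-epoxy alcohol.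

Key step: step 10

Remark: atom labels follow germacrane numbering of the target (C6 bears the lactone O, C7 the ring-fusion H, C11=C13 is the exocyclic methylene, C12 the lactone C=O, C8 the butanoate, C9 the acetate, C10 the alkene carbon bearing C14 = CHO, C4 the methyl-bearing alkene carbon); 4-methoxybenzyl propargyl ether and (S)-2-hydroxy-2-methylbutanoic acid are taken as purchasable.

Step 1
Reactants: 1 acrolein (prop-2-enal)
Product: 3 2-bromoprop-2-enal, via 2,3-dibromopropanal 2 (not isolated)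
Conditions: Br2, CH2Cl2, 0 °C; then Et3N, 0 °C
Reagents that add atoms: bromine, BrBr
Why: Bromination of the enal C=C followed by E1cB loss of HBr (bromination–dehydrobromination) should give the 2-bromoenal; no stereocentre is formed.

Step 2
Reactants: 3 2-bromoprop-2-enal; 4 methyl 2-[bis(2,2,2-trifluoroethoxy)phosphoryl]acetate
Product: 5 methyl (2Z)-4-bromopenta-2,4-dienoate
Conditions: KHMDS, 18-crown-6, THF, −78 °C
Reagents that add atoms: none
Why: Still–Gennari olefination; the electron-poor phosphonate makes oxaphosphetane collapse fast, so the kinetic Z-enoate should form.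

Step 3
Reactants: 5 methyl (2Z)-4-bromopenta-2,4-dienoate
Product: 6 (2Z)-4-bromopenta-2,4-dien-1-ol
Conditions: DIBAL-H (2.2 equiv), CH2Cl2, −78 °C; Rochelle salt work-up
Reagents that add atoms: none
Why: 1,2-Reduction of the enoate by DIBAL-H at low temperature should leave the Z geometry and the vinyl bromide untouched.

Step 4
Reactants: 6 (2Z)-4-bromopenta-2,4-dien-1-ol
Product: 7 [(2R,3R)-3-(1-bromoethenyl)oxiran-2-yl]methanol
Conditions: VO(Oi-Pr)3 (1 mol%), C2-symmetric chiral bis-hydroxamic acid ligand (2 mol%), t-BuOOH, toluene, 0 °C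
Reagents that add atoms: tert-butyl hydroperoxide, CC(C)(C)OO
Why: Hydroxyl-directed vanadium-catalysed asymmetric epoxidation of a Z-allylic alcohol keeps the cis geometry and sets both centres through the ligand (the hand that gives 2R,3R is used); the electron-poor, undirected bromoalkene should not react.

Step 5
Reactants: 7 [(2R,3R)-3-(1-bromoethenyl)oxiran-2-yl]methanol; 8 1-methoxy-4-[(prop-2-yn-1-yloxy)methyl]benzene
Product: 11 (2S,3S)-3-(1-bromoethenyl)-6-[(4-methoxyphenyl)methoxy]hex-4-yne-1,2-diol, via lithium acetylide 9 (not isolated), via diethylalkynylalane 10 (not isolated)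
Conditions: 8, n-BuLi, toluene/THF, −78 to 0 °C; Et2AlCl, 0 °C; then 7, 0 °C to rt; aq. Rochelle salt
Reagents that add atoms: none
Why: C3-selective opening of a 2,3-epoxy alcohol by an alkynylalane (aluminium alkoxide direction plus allylic activation) proceeds by SN2 inversion at C7 with C8 untouched, which fixes the C7/C8 relationship of the target.

Step 6
Reactants: 11 (2S,3S)-3-(1-bromoethenyl)-6-[(4-methoxyphenyl)methoxy]hex-4-yne-1,2-diol
Product: 12 [(2S,3S)-3-(1-bromoethenyl)-6-[(4-methoxyphenyl)methoxy]hex-4-yne-1,2-diyl]bis(oxy)bis[tert-butyl(dimethyl)silane]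
Conditions: TBSOTf (2.5 equiv), 2,6-lutidine, CH2Cl2, −78 to 0 °C
Reagents that add atoms: tert-butyldimethylsilyl triflate, CC(C)(C)[Si](C)(C)OS(=O)(=O)C(F)(F)F
Why: Silylation with the silyl triflate should protect both the primary (C9) and the hindered secondary (C8) hydroxyl without touching a stereocentre.

Step 7
Reactants: 12 bis-silyl ether
Product: 13 (4S,5S)-4-(1-bromoethenyl)-5,6-bis[(tert-butyldimethylsilyl)oxy]hex-2-yn-1-ol
Conditions: DDQ, CH2Cl2/pH 7 buffer, 0 °C to rt
Reagents that add atoms: none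
Why: Oxidative PMB cleavage by DDQ (benzylic oxocarbenium ion, hydrolysed by water) should free the propargylic alcohol while silyl ethers, alkyne and vinyl bromide stay inert.

Step 8
Reactants: 13 (4S,5S)-4-(1-bromoethenyl)-5,6-bis[(tert-butyldimethylsilyl)oxy]hex-2-yn-1-ol
Product: 14 (4S,5S)-5,6-bis[(tert-butyldimethylsilyl)oxy]-4-[1-(5,5-dimethyl-1,3,2-dioxaborinan-2-yl)ethenyl]hex-2-yn-1-ol
Conditions: bis(neopentyl glycolato)diboron, PdCl2(PPh3)2 (3 mol%), PPh3 (6 mol%), KOPh, toluene, 50 °C
Reagents that add atoms: bis(neopentyl glycolato)diboron, CC1(C)COB(OC1)B1OCC(C)(C)CO1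
Why: Miyaura borylation of the 2-bromo-1-alkene (oxidative addition, phenoxide-assisted B–B transmetalation, reductive elimination) should replace Br on C11 by the boronic ester.

Step 9
Reactants: 14 alkenylboronate propargylic alcohol
Product: 16 [(2S,3R)-3-[1-(5,5-dimethyl-1,3,2-dioxaborinan-2-yl)ethenyl]hexa-4,5-diene-1,2-diyl]bis(oxy)bis[tert-butyl(dimethyl)silane], via propargylic sulfonylhydrazine 15 (not isolated)
Conditions: 2-nitrobenzenesulfonylhydrazide, PPh3, DEAD, THF, −15 °C to rt
Reagents that add atoms: none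
Why: Myers allene synthesis: Mitsunobu N-alkylation of the sulfonylhydrazide, loss of sulfinic acid to the propargyl diazene and retro-ene loss of N2 should deliver the terminal allene C6=C5=CH2 without touching C7 or C8.

Step 10
Reactants: 16 allenyl alkenylboronate; 17 carbon dioxide
Product: 20 (4S,5R)-4-[(1S)-1,2-bis[(tert-butyldimethylsilyl)oxy]ethyl]-5-ethenyl-3-methylideneoxolan-2-one, via potassium allenoate 18 (not isolated), via allenoic acid 19 (not isolated)
Conditions: (IPr)CuCl (5 mol%), KOt-Bu (1.05 equiv), CO2 (1 atm), THF, 70 °C; then AcOH (1.1 equiv), Ph3PAuNTf2 (5 mol%), rt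
Reagents that add atoms: none
Why: Stage one is the NHC–copper-catalysed carboxylation of an alkenylboronic ester: tert-butoxide turns 16 into its ate complex, B-to-Cu transmetalation gives the C11 alkenylcopper, and CO2 inserts into Cu–C11 to form C11–C12 (carboxylate 18). Stage two, after protonation to 19, is the gold(I)-catalysed cycloisomerisation of a 4,5-allenoic acid: the carboxyl oxygen attacks C6 of the gold-activated C5=C6 bond anti to the metal and protodeauration leaves C5 as a vinyl group, forming O–C6. The lactone ring O–C6–C7–C11–C12 closes in the 5-exo-trig mode, which for this tether should be preferred over 6-endo attack at the central allene carbon. The new C6 stereocentre is controlled by C7 (1,2-induction): in the envelope transition state the large 1,2-bis(silyloxy)ethyl group on C7 and the gold-bound allene residue on C6 avoid each other, which should give the trans-4,5-disubstituted lactone. The step needs transmetalation without base-induced isomerisation of the skipped vinyl–allene (the alkoxide is bound as borate, so little free base remains) and trans facial selectivity (secured by the C7 substituent).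

Step 11
Reactants: 20 bis-silylated lactone
Product: 21 (4S,5R)-4-[(1S)-1-[(tert-butyldimethylsilyl)oxy]-2-hydroxyethyl]-5-ethenyl-3-methylideneoxolan-2-one
Conditions: HF·pyridine, pyridine, THF, 0 °C
Reagents that add atoms: none
Why: Selective desilylation: the primary silyl ether should cleave much faster than the hindered secondary one under buffered HF·pyridine.

Step 12
Reactants: 21 primary alcohol
Product: 22 (2S)-2-[(tert-butyldimethylsilyl)oxy]-2-[(2R,3S)-2-ethenyl-4-methylidene-5-oxooxolan-3-yl]acetaldehyde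
Conditions: Dess–Martin periodinane, CH2Cl2, 0 °C to rt
Reagents that add atoms: none
Why: Dess–Martin oxidation should give the α-silyloxy aldehyde under non-basic conditions that do not epimerise C8.

Step 13
Reactants: 23 4-bromo-2-methylbut-1-ene; 24 (2E)-3-(dimethylamino)prop-2-enal
Product: 26 (2E)-6-methylhepta-2,6-dienal, via homoallyl Grignard reagent 25 (not isolated)
Conditions: Mg, THF, rt; then 24, 0 °C; aq. HCl work-up
Reagents that add atoms: none
Why: Grignard 1,2-addition to the vinylogous formamide and acid-induced loss of dimethylamine (vinylogous Bouveault formylation) should give the conjugated E-enal.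

Step 14
Reactants: 26 (2E)-6-methylhepta-2,6-dienal
Product: 27 (2Z)-2-iodo-6-methylhepta-2,6-dienal
Conditions: I2, DMAP (cat.), K2CO3, THF/H2O, rt
Reagents that add atoms: iodine, II
Why: Amine-catalysed α-iodination of an enal (Baylis–Hillman-type conjugate addition of DMAP, iodination of the enolate, elimination) should give the Z-2-iodoenal, in which the chain lies trans to the formyl group.

Step 15
Reactants: 27 (2Z)-2-iodo-6-methylhepta-2,6-dienal
Product: 28 (2Z)-2-iodo-1,1-dimethoxy-6-methylhepta-2,6-diene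
Conditions: HC(OMe)3, PPTS (cat.), CH2Cl2, rt
Reagents that add atoms: trimethyl orthoformate, COC(OC)OC
Why: Acid-catalysed acetalisation masks C14 as the dimethyl acetal, so that the vinyl iodide can serve in the chromium coupling.

Step 16
Reactants: 22 lactone aldehyde; 28 vinyl iodide acetal
Product: 29 (4S,5R)-4-[(1S,2R,3E)-1-[(tert-butyldimethylsilyl)oxy]-3-(dimethoxymethyl)-2-hydroxy-7-methylocta-3,7-dien-1-yl]-5-ethenyl-3-methylideneoxolan-2-one
Conditions: CrCl2 (6 equiv), NiCl2 (2 mol%), DMSO, rt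
Reagents that add atoms: none
Why: Nozaki–Hiyama–Kishi coupling: the alkenylchromium forms with retention of alkene geometry and adds only to the aldehyde, and the new C9 centre should follow the polar Felkin–Anh model (attack anti to the C8 silyloxy group) to give the 8,9-anti alcohol.

Step 17
Reactants: 29 allylic alcohol
Product: 30 (1S,2R,3E)-1-[(tert-butyldimethylsilyl)oxy]-3-(dimethoxymethyl)-1-[(2R,3S)-2-ethenyl-4-methylidene-5-oxooxolan-3-yl]-7-methylocta-3,7-dien-2-yl acetate
Conditions: Ac2O, pyridine, DMAP (cat.), CH2Cl2, 0 °C to rt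
Reagents that add atoms: acetic anhydride, CC(=O)OC(C)=O
Why: DMAP-catalysed acetylation of the secondary allylic alcohol installs the C9 acetate of the target.

Step 18
Reactants: 30 silyl ether acetate
Product: 31 (1S,2R,3E)-3-(dimethoxymethyl)-1-[(2R,3R)-2-ethenyl-4-methylidene-5-oxooxolan-3-yl]-1-hydroxy-7-methylocta-3,7-dien-2-yl acetate
Conditions: HF·pyridine, pyridine, THF, 0 °C to rt
Reagents that add atoms: none
Why: Buffered fluoride desilylation should free the C8 hydroxyl without a basic alkoxide (no acetyl migration) and leave the acetal in place, which keeps C14 from forming a lactol with the new hydroxyl.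

Step 19
Reactants: 32 (2S)-2-hydroxy-2-methylbutanoic acid
Product: 33 (2S)-2-(acetyloxy)-2-methylbutanoic acid
Conditions: AcCl (neat), 50 °C; then H2O
Reagents that add atoms: acetyl chloride, CC(=O)Cl
Why: O-Acetylation of the tertiary α-hydroxy acid; the quaternary stereocentre cannot epimerise.

Step 20
Reactants: 33 (2S)-2-(acetyloxy)-2-methylbutanoic acid
Product: 34 (2S)-1-chloro-2-methyl-1-oxobutan-2-yl acetate
Conditions: (COCl)2, DMF (cat.), CH2Cl2, 0 °C to rt
Reagents that add atoms: oxalyl chloride, ClC(=O)C(=O)Cl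
Why: Acid chloride formation through the Vilsmeier intermediate; with no α-hydrogen neither ketene formation nor racemisation is possible.

Step 21
Reactants: 31 C8 alcohol; 34 acid chloride
Product: 35 (1S,2R,3E)-2-(acetyloxy)-3-(dimethoxymethyl)-1-[(2R,3S)-2-ethenyl-4-methylidene-5-oxooxolan-3-yl]-7-methylocta-3,7-dien-1-yl (2S)-2-(acetyloxy)-2-methylbutanoate
Conditions: pyridine, DMAP, CH2Cl2, 0 to 40 °C
Reagents that add atoms: none
Why: DMAP-catalysed acylation (acylpyridinium intermediate) of the C8 hydroxyl should install the butanoate with all stereocentres unchanged.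

Step 22
Reactants: 35 diester acetal
Product: 36 (1S,2R,3E)-2-(acetyloxy)-1-[(2R,3S)-2-ethenyl-4-methylidene-5-oxooxolan-3-yl]-3-formyl-7-methylocta-3,7-dien-1-yl (2S)-2-(acetyloxy)-2-methylbutanoate
Conditions: PPTS (cat.), acetone/H2O, rt
Reagents that add atoms: water, O
Why: Mild acid hydrolysis of the dimethyl acetal through the conjugated oxocarbenium ion should release the enal while esters and lactone survive.

Step 23
Reactants: 36 enal diene
Product: 37 target CNP0499875.1
Conditions: Hoveyda–Grubbs second-generation catalyst (10 mol%), toluene (1 mM), 80 °C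
Reagents that add atoms: none
Why: Ring-closing metathesis between the C6 vinyl group and the isopropenyl terminus should form the trisubstituted C4=C5 bond as the ring-cis (4Z) isomer expected for a ten-membered ring; the α-methylene lactone and the enal alkene are poor metathesis partners.

**Compound list**

1 | acrolein | C=CC=O | starting material
2 | 2,3-dibromopropanal | O=CC(Br)CBr | intermediate (not isolated)
3 | 2-bromoprop-2-enal | C=C(Br)C=O | intermediate
4 | methyl 2-[bis(2,2,2-trifluoroethoxy)phosphoryl]acetate | COC(=O)CP(=O)(OCC(F)(F)F)OCC(F)(F)F | starting material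
5 | methyl (2Z)-4-bromopenta-2,4-dienoate | COC(=O)/C=C\C(Br)=C | intermediate
6 | (2Z)-4-bromopenta-2,4-dien-1-ol | OC/C=C\C(Br)=C | intermediate
7 | [(2R,3R)-3-(1-bromoethenyl)oxiran-2-yl]methanol | OC[C@H]1O[C@H]1C(Br)=C | intermediate
8 | 1-methoxy-4-[(prop-2-yn-1-yloxy)methyl]benzene | C#CCOCc1ccc(OC)cc1 | starting material
9 | {3-[(4-methoxyphenyl)methoxy]prop-1-yn-1-yl}lithium | [Li]C#CCOCc1ccc(OC)cc1 | intermediate (not isolated)
10 | diethyl{3-[(4-methoxyphenyl)methoxy]prop-1-yn-1-yl}alumane | CC[Al](CC)C#CCOCc1ccc(OC)cc1 | intermediate (not isolated)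
11 | (2S,3S)-3-(1-bromoethenyl)-6-[(4-methoxyphenyl)methoxy]hex-4-yne-1,2-diol | OC[C@@H](O)[C@@H](C(Br)=C)C#CCOCc1ccc(OC)cc1 | intermediate
12 | [(2S,3S)-3-(1-bromoethenyl)-6-[(4-methoxyphenyl)methoxy]hex-4-yne-1,2-diyl]bis(oxy)bis[tert-butyl(dimethyl)silane] | CC(C)(C)[Si](C)(C)OC[C@@H](O[Si](C)(C)C(C)(C)C)[C@@H](C(Br)=C)C#CCOCc1ccc(OC)cc1 | intermediate
13 | (4S,5S)-4-(1-bromoethenyl)-5,6-bis[(tert-butyldimethylsilyl)oxy]hex-2-yn-1-ol | CC(C)(C)[Si](C)(C)OC[C@@H](O[Si](C)(C)C(C)(C)C)[C@@H](C(Br)=C)C#CCO | intermediate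
14 | (4S,5S)-5,6-bis[(tert-butyldimethylsilyl)oxy]-4-[1-(5,5-dimethyl-1,3,2-dioxaborinan-2-yl)ethenyl]hex-2-yn-1-ol | CC(C)(C)[Si](C)(C)OC[C@@H](O[Si](C)(C)C(C)(C)C)[C@@H](C(=C)B1OCC(C)(C)CO1)C#CCO | intermediate
15 | N-[(4S,5S)-5,6-bis[(tert-butyldimethylsilyl)oxy]-4-[1-(5,5-dimethyl-1,3,2-dioxaborinan-2-yl)ethenyl]hex-2-yn-1-yl]-2-nitrobenzenesulfonohydrazide | CC(C)(C)[Si](C)(C)OC[C@@H](O[Si](C)(C)C(C)(C)C)[C@@H](C(=C)B1OCC(C)(C)CO1)C#CCN(N)S(=O)(=O)c1ccccc1[N+](=O)[O-] | intermediate (not isolated)
16 | [(2S,3R)-3-[1-(5,5-dimethyl-1,3,2-dioxaborinan-2-yl)ethenyl]hexa-4,5-diene-1,2-diyl]bis(oxy)bis[tert-butyl(dimethyl)silane] | CC(C)(C)[Si](C)(C)OC[C@@H](O[Si](C)(C)C(C)(C)C)[C@@H](C(=C)B1OCC(C)(C)CO1)C=C=C | intermediate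
17 | carbon dioxide | O=C=O | starting material
18 | potassium (3R)-3-[(1S)-1,2-bis[(tert-butyldimethylsilyl)oxy]ethyl]-2-methylidenehexa-4,5-dienoate | CC(C)(C)[Si](C)(C)OC[C@@H](O[Si](C)(C)C(C)(C)C)[C@@H](C(=C)C(=O)[O-])C=C=C.[K+] | intermediate (not isolated)
19 | (3R)-3-[(1S)-1,2-bis[(tert-butyldimethylsilyl)oxy]ethyl]-2-methylidenehexa-4,5-dienoic acid | CC(C)(C)[Si](C)(C)OC[C@@H](O[Si](C)(C)C(C)(C)C)[C@@H](C(=C)C(=O)O)C=C=C | intermediate (not isolated)
20 | (4S,5R)-4-[(1S)-1,2-bis[(tert-butyldimethylsilyl)oxy]ethyl]-5-ethenyl-3-methylideneoxolan-2-one | C=C1C(=O)O[C@H](C=C)[C@H]1[C@H](O[Si](C)(C)C(C)(C)C)CO[Si](C)(C)C(C)(C)C | intermediate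
21 | (4S,5R)-4-[(1S)-1-[(tert-butyldimethylsilyl)oxy]-2-hydroxyethyl]-5-ethenyl-3-methylideneoxolan-2-one | C=C1C(=O)O[C@H](C=C)[C@H]1[C@H](O[Si](C)(C)C(C)(C)C)CO | intermediate
22 | (2S)-2-[(tert-butyldimethylsilyl)oxy]-2-[(2R,3S)-2-ethenyl-4-methylidene-5-oxooxolan-3-yl]acetaldehyde | C=C1C(=O)O[C@H](C=C)[C@H]1[C@H](O[Si](C)(C)C(C)(C)C)C=O | intermediate
23 | 4-bromo-2-methylbut-1-ene | CC(=C)CCBr | starting material
24 | (2E)-3-(dimethylamino)prop-2-enal | CN(C)/C=C/C=O | starting material
25 | (3-methylbut-3-en-1-yl)magnesium bromide | CC(=C)CC[Mg]Br | intermediate (not isolated)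
26 | (2E)-6-methylhepta-2,6-dienal | O=C/C=C/CCC(C)=C | intermediate
27 | (2Z)-2-iodo-6-methylhepta-2,6-dienal | O=C/C(I)=C/CCC(C)=C | intermediate
28 | (2Z)-2-iodo-1,1-dimethoxy-6-methylhepta-2,6-diene | COC(OC)/C(I)=C/CCC(C)=C | intermediate
29 | (4S,5R)-4-[(1S,2R,3E)-1-[(tert-butyldimethylsilyl)oxy]-3-(dimethoxymethyl)-2-hydroxy-7-methylocta-3,7-dien-1-yl]-5-ethenyl-3-methylideneoxolan-2-one | C=C1C(=O)O[C@H](C=C)[C@H]1[C@H](O[Si](C)(C)C(C)(C)C)[C@H](O)/C(C(OC)OC)=C\CCC(C)=C | intermediate
30 | (1S,2R,3E)-1-[(tert-butyldimethylsilyl)oxy]-3-(dimethoxymethyl)-1-[(2R,3S)-2-ethenyl-4-methylidene-5-oxooxolan-3-yl]-7-methylocta-3,7-dien-2-yl acetate | C=C1C(=O)O[C@H](C=C)[C@H]1[C@H](O[Si](C)(C)C(C)(C)C)[C@H](OC(C)=O)/C(C(OC)OC)=C\CCC(C)=C | intermediate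
31 | (1S,2R,3E)-3-(dimethoxymethyl)-1-[(2R,3R)-2-ethenyl-4-methylidene-5-oxooxolan-3-yl]-1-hydroxy-7-methylocta-3,7-dien-2-yl acetate | C=C1C(=O)O[C@H](C=C)[C@H]1[C@H](O)[C@H](OC(C)=O)/C(C(OC)OC)=C\CCC(C)=C | intermediate
32 | (2S)-2-hydroxy-2-methylbutanoic acid | OC(=O)[C@](C)(CC)O | starting material
33 | (2S)-2-(acetyloxy)-2-methylbutanoic acid | OC(=O)[C@](C)(CC)OC(C)=O | intermediate
34 | (2S)-1-chloro-2-methyl-1-oxobutan-2-yl acetate | ClC(=O)[C@](C)(CC)OC(C)=O | intermediate
35 | (1S,2R,3E)-2-(acetyloxy)-3-(dimethoxymethyl)-1-[(2R,3S)-2-ethenyl-4-methylidene-5-oxooxolan-3-yl]-7-methylocta-3,7-dien-1-yl (2S)-2-(acetyloxy)-2-methylbutanoate | C=C1C(=O)O[C@H](C=C)[C@H]1[C@H](OC(=O)[C@](C)(CC)OC(C)=O)[C@H](OC(C)=O)/C(C(OC)OC)=C\CCC(C)=C | intermediate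
36 | (1S,2R,3E)-2-(acetyloxy)-1-[(2R,3S)-2-ethenyl-4-methylidene-5-oxooxolan-3-yl]-3-formyl-7-methylocta-3,7-dien-1-yl (2S)-2-(acetyloxy)-2-methylbutanoate | C=C1C(=O)O[C@H](C=C)[C@H]1[C@H](OC(=O)[C@](C)(CC)OC(C)=O)[C@H](OC(C)=O)/C(C=O)=C\CCC(C)=C | intermediate
37 | CNP0499875.1: (6R,7S,8S,9R)-9-acetoxy-8-[(2S)-2-acetoxy-2-methylbutanoyloxy]-14-oxogermacra-1(10)E,4Z,11(13)-trien-12,6-olide | C=C1C(=O)O[C@@H]2/C=C(/C)CC/C=C(/C=O)[C@@H](OC(C)=O)[C@@H](OC(=O)[C@](C)(CC)OC(C)=O)[C@@H]12 | target

**Step count.** Total: 23 steps. Longest linear sequence: 18 steps (steps 1–12, 16–18, 21–23).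

**Steps most likely to fail**

Step 10 (key step). The anti-oxyauration may show poor facial selectivity at C6, so that cis-lactone forms as well, or the skipped vinyl–allene may isomerise under the basic carboxylation. The fallback sets out from bromide 13 and separates the two bond formations. Myers allene synthesis on 13 should give [(2S,3S)-3-(1-bromoethenyl)hexa-4,5-diene-1,2-diyl]bis(oxy)bis[tert-butyl(dimethyl)silane] F1. Bromine–lithium exchange (t-BuLi, −78 °C) and quenching with CO2 should give acid 19, which is now isolated. Acid 19 is then cyclised with Pd(0)/dppf: hydropalladation of the allene gives a π-allylpalladium carboxylate whose C–O bond formation is reversible, so the lactone is formed under thermodynamic control (trans). The fallback returns to the route at 20.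

Step 23. Ring closure to the trisubstituted ten-membered alkene may lose to oligomerisation, or the catalyst may be held up by the ester- and enal-rich substrate. The fallback sets out from acetate 30 and closes the ring before C8 and C14 are elaborated. Metathesis of 30 should give the macrocyclic silyl ether acetal F3; buffered HF·pyridine frees the macrocyclic C8 alcohol F4 (the acetal still masks C14, so no lactol can form); acylation with 34 gives the macrocyclic diester acetal F5; hydrolysis of the acetal (PPTS, wet acetone) returns to the route at 37.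

Step 16. Felkin–Anh control at C9 may be weak, or the α-silyloxy aldehyde may epimerise at C8 during the slow chromium coupling. The fallback sets out from 29 obtained as a C9 epimer mixture. Dess–Martin oxidation gives the enone (4S,5R)-4-[(1S,3Z)-1-[(tert-butyldimethylsilyl)oxy]-3-(dimethoxymethyl)-7-methyl-2-oxoocta-3,7-dien-1-yl]-5-ethenyl-3-methylideneoxolan-2-one F2. Reagent-controlled 1,2-reduction (Corey–Bakshi–Shibata oxazaborolidine, BH3·SMe2) then sets C9 independently of the addition step and returns to the route at 29.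

Further compounds
F1 | step 10 | [(2S,3S)-3-(1-bromoethenyl)hexa-4,5-diene-1,2-diyl]bis(oxy)bis[tert-butyl(dimethyl)silane] | CC(C)(C)[Si](C)(C)OC[C@@H](O[Si](C)(C)C(C)(C)C)[C@@H](C(Br)=C)C=C=C
F2 | step 16 | (4S,5R)-4-[(1S,3Z)-1-[(tert-butyldimethylsilyl)oxy]-3-(dimethoxymethyl)-7-methyl-2-oxoocta-3,7-dien-1-yl]-5-ethenyl-3-methylideneoxolan-2-one | C=C1C(=O)O[C@H](C=C)[C@H]1[C@H](O[Si](C)(C)C(C)(C)C)C(=O)/C(C(OC)OC)=C\CCC(C)=C
F3 | step 23 | macrocyclic silyl ether acetal (target skeleton with C8 OTBS and C14 as dimethyl acetal) | C=C1C(=O)O[C@@H]2/C=C(/C)CC/C=C(/C(OC)OC)[C@@H](OC(C)=O)[C@@H](O[Si](C)(C)C(C)(C)C)[C@@H]12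
F4 | step 23 | macrocyclic C8 alcohol (C14 as dimethyl acetal) | C=C1C(=O)O[C@@H]2/C=C(/C)CC/C=C(/C(OC)OC)[C@@H](OC(C)=O)[C@@H](O)[C@@H]12
F5 | step 23 | macrocyclic diester acetal (target with C14 as dimethyl acetal) | C=C1C(=O)O[C@@H]2/C=C(/C)CC/C=C(/C(OC)OC)[C@@H](OC(C)=O)[C@@H](OC(=O)[C@](C)(CC)OC(C)=O)[C@@H]12
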